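**Retrosynthetic overview**
- The dihydropyranone ring is closed last, by a catalyst-controlled 6-endo oxa-Michael addition within a fully substituted, open-chain crotonyl triketone; this sets the C2 stereocentre.
- The crotonyl side chain comes from an acetyl group by aldol condensation with acetaldehyde, done only after dearomatisation so the enone cannot close early.
- The quaternary carbon (C8) comes from a palladium-catalysed asymmetric dearomative C-geranylation of an aromatic methyl/prenyl acylphloroglucinol.
- That arene comes from 2,4,6-trihydroxytoluene by Friedel–Crafts acetylation and C-prenylation.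
- Ring order: the carbocycle is bought as an arene and dearomatised; the only ring built is the O-heterocycle, in the final step.

Assumptions: 2,4,6-trihydroxytoluene is taken as a catalogue chemical; the handedness of the ligand in step 3 and of the acid in step 5 is assigned by analogy, and the mirror-image catalyst is used if the first run shows the opposite sense; the dearomatised triketones are drawn and named in the tautomer that matches the target, and their CIP descriptors refer to that drawing.

**Step 1**
Reactants: 1 2,4,6-trihydroxytoluene (2-methylbenzene-1,3,5-triol); 2 acetic anhydride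
Product: 3 1-(2,4,6-trihydroxy-3-methylphenyl)ethan-1-one
Conditions: Ac2O (1.05 equiv), MeSO3H (cat.), AcOH, 80 °C
Reagents that add atoms: 2 acetic anhydride, CC(=O)OC(C)=O
Why: Friedel–Crafts C-acylation of the very electron-rich arene at one of its two equivalent free ring positions, the first acetyl group deactivating the ring against a second acylation.

**Step 2**
Reactants: 3 1-(2,4,6-trihydroxy-3-methylphenyl)ethan-1-one; 4 prenyl bromide (1-bromo-3-methylbut-2-ene)
Product: 5 1-[2,4,6-trihydroxy-3-methyl-5-(3-methylbut-2-en-1-yl)phenyl]ethan-1-one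
Conditions: prenyl bromide (1.0 equiv), 10% aq. KOH, 0 °C
Reagents that add atoms: 4 prenyl bromide, CC(C)=CCBr
Why: Classical C-alkylation (C-prenylation) of the ambident acylphloroglucinolate in water, where the protic medium favours carbon over oxygen attack and the only unsubstituted ring carbon reacts with re-aromatisation.

**Step 3**
Reactants: 5 1-[2,4,6-trihydroxy-3-methyl-5-(3-methylbut-2-en-1-yl)phenyl]ethan-1-one; 6 geranyl acetate ((2E)-3,7-dimethylocta-2,6-dien-1-yl acetate)
Product: 7 (6R)-4-acetyl-6-[(2E)-3,7-dimethylocta-2,6-dien-1-yl]-3,5-dihydroxy-6-methyl-2-(3-methylbut-2-en-1-yl)cyclohexa-2,4-dien-1-one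
Conditions: Pd2(dba)3·CHCl3 (2.5 mol %), (R,R)-DACH-phenyl Trost ligand (N,N'-[(1R,2R)-cyclohexane-1,2-diyl]bis[2-(diphenylphosphanyl)benzamide], 7.5 mol %), Et3N (1.2 equiv), degassed CH2Cl2, 0 °C
Reagents that add atoms: 6 geranyl acetate, CC(C)=CCC/C(C)=C/COC(C)=O
Why: Proposed new method: zerovalent palladium ionises geranyl acetate to a π-geranyl complex that is attacked at its unsubstituted terminus (linear product, E geometry kept) by the triethylammonium phenoxide of 5 at the methyl-bearing ring carbon, the less hindered of the two substituted nucleophilic carbons, while the chiral pocket of the ligand selects one face of the planar nucleophile to give the (R) quaternary centre and the product is protected from re-ionisation as its triketonate; the closest known reaction type is the Trost-ligand palladium-catalysed asymmetric allylic dearomatisation of naphthols and phloroglucinols (Tsuji–Trost asymmetric allylic alkylation).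

**Step 4**
Reactants: 7 (6R)-4-acetyl-6-[(2E)-3,7-dimethylocta-2,6-dien-1-yl]-3,5-dihydroxy-6-methyl-2-(3-methylbut-2-en-1-yl)cyclohexa-2,4-dien-1-one; 8 acetaldehyde
Product: 10 (6R)-4-[(2E)-but-2-enoyl]-6-[(2E)-3,7-dimethylocta-2,6-dien-1-yl]-3,5-dihydroxy-6-methyl-2-(3-methylbut-2-en-1-yl)cyclohexa-2,4-dien-1-one, via beta-hydroxy ketone 9 (not isolated)
Conditions: MeCHO (5 equiv, in portions), piperidine (30 mol %), AcOH (30 mol %), 4 Å MS, CHCl3, sealed tube, 40 °C; cold 0.5 M HCl wash; used promptly
Reagents that add atoms: 8 acetaldehyde, CC=O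
Why: Amine-catalysed aldol condensation (Knoevenagel/Claisen–Schmidt type) at the acetyl methyl group, the reaction type that converts acetyl β-triketones such as dehydroacetic acid into enoyl triketones, gives the (E)-enone, which stays open under these conditions because its triketonate is a poor oxa-Michael donor, and the quaternary centre is not touched.

**Step 5**
Reactants: 10 (6R)-4-[(2E)-but-2-enoyl]-6-[(2E)-3,7-dimethylocta-2,6-dien-1-yl]-3,5-dihydroxy-6-methyl-2-(3-methylbut-2-en-1-yl)cyclohexa-2,4-dien-1-one
Product: 11 (2S,8R)-8-[(2E)-3,7-dimethylocta-2,6-dien-1-yl]-5-hydroxy-2,8-dimethyl-6-(3-methylbut-2-en-1-yl)-2,3-dihydro-4H-chromene-4,7(8H)-dione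
Conditions: (R)-TRIP ((R)-3,3'-bis(2,4,6-triisopropylphenyl)-1,1'-binaphthyl-2,2'-diyl hydrogen phosphate, 10 mol %), toluene, −20 to 0 °C
Reagents that add atoms: none
Why: Proposed new method: biomimetic 6-endo-trig oxa-Michael addition in which the enol OH between the acyl-bearing and prenyl-bearing carbons chelates the acyl carbonyl (it remains as the chelated 5-OH of the product) and so holds the alkene over the oxygen next to the quaternary carbon, which adds to the β-carbon, while the chiral phosphoric acid, some three to four pK units stronger than the substrate's own vinylogous acid, hydrogen-bonds both the enone carbonyl and the attacking oxygen and fixes the face of the β-carbon to give (2S) with the remote (8R) centre untouched; the closest known reaction types are the chiral-phosphoric-acid-catalysed intramolecular oxa-Michael cyclisation to tetrahydropyrans and the cinchona-thiourea-catalysed oxa-Michael closure of 2'-hydroxy enones to chromanones.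

**Compound list**
1 | 2,4,6-trihydroxytoluene (2-methylbenzene-1,3,5-triol) | Cc1c(O)cc(O)cc1O | starting material
2 | acetic anhydride | CC(=O)OC(C)=O | starting material
3 | 1-(2,4,6-trihydroxy-3-methylphenyl)ethan-1-one | CC(=O)c1c(O)cc(O)c(C)c1O | intermediate
4 | prenyl bromide (1-bromo-3-methylbut-2-ene) | CC(C)=CCBr | starting material
5 | 1-[2,4,6-trihydroxy-3-methyl-5-(3-methylbut-2-en-1-yl)phenyl]ethan-1-one | CC(=O)c1c(O)c(C)c(O)c(CC=C(C)C)c1O | intermediate
6 | geranyl acetate ((2E)-3,7-dimethylocta-2,6-dien-1-yl acetate) | CC(C)=CCC/C(C)=C/COC(C)=O | starting material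
7 | (6R)-4-acetyl-6-[(2E)-3,7-dimethylocta-2,6-dien-1-yl]-3,5-dihydroxy-6-methyl-2-(3-methylbut-2-en-1-yl)cyclohexa-2,4-dien-1-one | CC(C)=CCC/C(C)=C/C[C@@]1(C)C(=O)C(CC=C(C)C)=C(O)C(C(C)=O)=C1O | intermediate
8 | acetaldehyde | CC=O | starting material
9 | (6R)-6-[(2E)-3,7-dimethylocta-2,6-dien-1-yl]-3,5-dihydroxy-4-(3-hydroxybutanoyl)-6-methyl-2-(3-methylbut-2-en-1-yl)cyclohexa-2,4-dien-1-one (both carbinol epimers; not isolated) | CC(C)=CCC/C(C)=C/C[C@@]1(C)C(=O)C(CC=C(C)C)=C(O)C(C(=O)CC(C)O)=C1O | intermediate
10 | (6R)-4-[(2E)-but-2-enoyl]-6-[(2E)-3,7-dimethylocta-2,6-dien-1-yl]-3,5-dihydroxy-6-methyl-2-(3-methylbut-2-en-1-yl)cyclohexa-2,4-dien-1-one | CC(C)=CCC/C(C)=C/C[C@@]1(C)C(=O)C(CC=C(C)C)=C(O)C(C(=O)/C=C/C)=C1O | intermediate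
11 | (2S,8R)-8-[(2E)-3,7-dimethylocta-2,6-dien-1-yl]-5-hydroxy-2,8-dimethyl-6-(3-methylbut-2-en-1-yl)-2,3-dihydro-4H-chromene-4,7(8H)-dione | CC(C)=CCC/C(C)=C/C[C@@]1(C)C(=O)C(CC=C(C)C)=C(O)C2=C1O[C@@H](C)CC2=O | target

**Totals**
Total step count: 5. Longest linear sequence: 5 steps (1 → 3 → 5 → 7 → 10 → 11).

**Steps most likely to fail, with fallbacks**

Step 5 is the riskiest. The uncertainties are the face selectivity, which of the two flanking enol oxygens closes the ring, and a racemic background closure of 10. The fallback sets out from 10 and comes back at 11. The ring is closed without chiral control (diphenyl phosphate 10 mol %, toluene, room temperature) to give 11 together with the (2R,8R)-epimer of 11 F1. The two diastereomers are separated by preparative HPLC. F1 is returned to 10 by base-induced retro-oxa-Michael ring opening (DBU, THF, then cold dilute HCl) and cycled again.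

Step 3 is next. The uncertainties are C- versus O-allylation, attack at the methyl-bearing versus the prenyl-bearing carbon, and the enantiomeric excess. The fallback sets out from 5 and comes back at 7. Catalyst-free dearomative C-geranylation of the sodium phenoxide of 5 with geranyl bromide (NaOMe, MeOH, 0 °C) gives the racemate, that is 7 together with the (6S)-enantiomer of 7 F2. The enantiomers are separated by preparative chromatography on a chiral stationary phase, and 7 is carried on.

Step 4 is third. The uncertainties are self-condensation of acetaldehyde, conjugate addition of the amine to the product, and premature ring closure. The fallback sets out from 7 and comes back at 10 and uses stoichiometric enolate chemistry instead of amine catalysis. The lithium trianion of 7 (LiN(iPr)2 3.2 equiv, THF, −78 °C) adds to acetaldehyde to give the lithium aldolate of 9. This is acetylated in the same flask (Ac2O 1.05 equiv) to the beta-acetoxy ketone F3. Further LiN(iPr)2 (1.2 equiv, −78 to 0 °C) expels acetate by E1cB elimination to give 10 as its dianion, which is released by a cold dilute acid quench.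

**Further compounds**
F1 | step 5 | (2R,8R)-8-[(2E)-3,7-dimethylocta-2,6-dien-1-yl]-5-hydroxy-2,8-dimethyl-6-(3-methylbut-2-en-1-yl)-2,3-dihydro-4H-chromene-4,7(8H)-dione | CC(C)=CCC/C(C)=C/C[C@@]1(C)C(=O)C(CC=C(C)C)=C(O)C2=C1O[C@H](C)CC2=O
F2 | step 3 | (6S)-4-acetyl-6-[(2E)-3,7-dimethylocta-2,6-dien-1-yl]-3,5-dihydroxy-6-methyl-2-(3-methylbut-2-en-1-yl)cyclohexa-2,4-dien-1-one | CC(C)=CCC/C(C)=C/C[C@]1(C)C(=O)C(CC=C(C)C)=C(O)C(C(C)=O)=C1O
F3 | step 4 | (6R)-4-(3-acetoxybutanoyl)-6-[(2E)-3,7-dimethylocta-2,6-dien-1-yl]-3,5-dihydroxy-6-methyl-2-(3-methylbut-2-en-1-yl)cyclohexa-2,4-dien-1-one | CC(C)=CCC/C(C)=C/C[C@@]1(C)C(=O)C(CC=C(C)C)=C(O)C(C(=O)CC(C)OC(C)=O)=C1O
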